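## Retrosynthetic overview

1. The target is epiafzelechin-(4β→8)-epiafzelechin-(4β→8)-4'-O-methylepigallocatechin. The last operations are reductive removal of two 3-O-pivalates and hydrogenolysis of eleven benzyl ethers; the complete bottom unit comes from (−)-epigallocatechin by 4'-O-methylation.
2. Ring C of the top unit is cut across O1–C2 and C3–C4 into an ortho-quinone methide (o-QM: O1=C8a–C4a=C4 of the top ring A, with C4 carrying C8 of the middle unit) and the (Z)-enol pivalate of (4-benzyloxyphenyl)acetaldehyde as the C3–C2 unit. The same cut, one round earlier, removes ring C of the middle unit.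
3. Enabling feature: C4 of each upper unit is doubly benzylic, held between C4a of a phloroglucinol ring A (whose O1 phenol is ortho to C4a) and C8 of the ring A below, so a diaryl carbinol ionises to the o-QM. C2 carries a 4-oxyphenyl ring, which makes C3 the nucleophilic alkene terminus.
4. The carbinols arise by aryllithium additions: the 8-lithio bottom unit adds to 4,6-bis(benzyloxy)-2-hydroxyisophthalaldehyde (ring A of the middle unit; its second formyl group becomes the C8 handle), then ortho-lithiated 3,5-bis(benzyloxy)phenoxide (ring A of the top unit) adds to that formyl group.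
5. Order of ring formation: bottom unit (chiral pool), then ring C of the middle unit (step 9), then ring C of the top unit (step 11).

Key step: step 11

Remark: the chiral acid of steps 9 and 11 is used as one enantiomer, whichever is the matched antipode. Both annulations create the same (2R,3R,4β) unit, so the same antipode serves both; the sense of induction would be fixed on carbinol 14 before step 11 is run.

## Route

Step 1
Reactants: 1 1-(benzyloxy)-4-ethynylbenzene; 2 pivalic acid
Product: 3 (Z)-2-[4-(benzyloxy)phenyl]ethenyl pivalate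
Conditions: [RuCl2(p-cymene)]2 (1 mol %), P(4-ClC6H4)3, 4-(dimethylamino)pyridine, toluene, 60 °C
Reagents that add atoms: none
Why: Ruthenium-catalysed anti-Markovnikov addition of a carboxylic acid to a terminal alkyne (Gooßen–Dixneuf enol ester synthesis) proceeds through a ruthenium vinylidene and should deliver the (Z)-enol ester; no stereocentre is formed.

Step 2
Reactants: 4 3,5-bis(benzyloxy)phenol
Product: 5 4,6-bis(benzyloxy)-2-hydroxybenzene-1,3-dicarbaldehyde
Conditions: MgCl2, Et3N, (CH2O)n (excess), MeCN, reflux; aq HCl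
Reagents that add atoms: paraformaldehyde (as formaldehyde), C=O
Why: In the Casiraghi–Skattebøl magnesium-mediated ortho-formylation the magnesium phenoxide delivers formaldehyde only to the two positions ortho to the phenol, and a second equivalent of formaldehyde oxidises each hydroxymethyl group, so both ortho positions should be formylated.

Step 3
Reactants: 4 3,5-bis(benzyloxy)phenol
Product: 6 3,5-bis(benzyloxy)-2-bromophenol
Conditions: NBS (1.0 equiv), i-Pr2NH (10 mol %), CH2Cl2, −78 → 0 °C
Reagents that add atoms: N-bromosuccinimide, O=C1CCC(=O)N1Br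
Why: Amine-catalysed ortho-selective electrophilic bromination of a phenol (a hydrogen-bonded N-bromoamine delivers bromine next to the OH) should give the ortho-bromophenol, one equivalent at low temperature limiting dibromination.

Step 4
Reactants: 7 (−)-epigallocatechin
Product: 8 4'-O-methyl-(−)-epigallocatechin
Conditions: MeI (1.05 equiv), K2CO3 (1.0 equiv), acetone, rt, argon
Reagents that add atoms: iodomethane, CI
Why: Williamson O-methylation with one equivalent of weak base should take place at the 4'-OH, the most acidic phenol because its phenoxide is flanked by two hydrogen-bond-donating OH groups; the two stereocentres are untouched and the methyl ether then blocks base-induced C2 epimerisation.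

Step 5
Reactants: 8 4'-O-methyl-(−)-epigallocatechin
Product: 9 5,7,3',5'-tetra-O-benzyl-4'-O-methylepigallocatechin
Conditions: BnBr (4.4 equiv), K2CO3, DMF, 0 °C → rt
Reagents that add atoms: benzyl bromide, BrCc1ccccc1
Why: Williamson benzylation with carbonate base should etherify the four remaining phenols and leave the aliphatic 3-OH free.

Step 6
Reactants: 9 5,7,3',5'-tetra-O-benzyl-4'-O-methylepigallocatechin
Product: 10 3,5,7,3',5'-penta-O-benzyl-4'-O-methylepigallocatechin
Conditions: NaH, BnBr, n-Bu4NI (cat.), DMF, 0 °C → rt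
Reagents that add atoms: benzyl bromide, BrCc1ccccc1
Why: Williamson etherification of the secondary alkoxide should make the unit inert to the organolithium and carbocation chemistry that follows.

Step 7
Reactants: 10 3,5,7,3',5'-penta-O-benzyl-4'-O-methylepigallocatechin
Product: 11 8-bromo-3,5,7,3',5'-penta-O-benzyl-4'-O-methylepigallocatechin
Conditions: NBS (1.0 equiv), CH2Cl2, −78 → −20 °C
Reagents that add atoms: N-bromosuccinimide, O=C1CCC(=O)N1Br
Why: Electrophilic aromatic bromination should occur at C8 of ring A (between O1 and the 7-benzyloxy group), the most nucleophilic position of 5,7-dialkoxyflavans, as is usual for benzylated catechins.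

Step 8
Reactants: 11 8-bromo-3,5,7,3',5'-penta-O-benzyl-4'-O-methylepigallocatechin; 5 4,6-bis(benzyloxy)-2-hydroxybenzene-1,3-dicarbaldehyde
Product: 14 [4,6-bis(benzyloxy)-3-formyl-2-hydroxyphenyl](flavan-8-yl)methanol of the bottom unit (mixture of carbinol epimers), via sodium phenoxide 12 (not isolated), via aryllithium 13 (not isolated)
Conditions: 5 (2.5 equiv), NaH, THF, 0 °C; separately 11, n-BuLi (1.05 equiv), THF, −78 °C; 13 added to 12, −78 → −20 °C; aq NH4Cl; 14 used crude
Reagents that add atoms: none
Why: Bromine–lithium exchange and 1,2-addition of the aryllithium to an aldehyde should give the mono-adduct, because the pre-formed phenoxide spares the organometallic and the remaining formyl group becomes a deactivated vinylogous carboxylate after the first addition; the new carbinol centre is erased in step 9.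

Step 9
Reactants: 14 carbinol of step 8; 3 (Z)-2-[4-(benzyloxy)phenyl]ethenyl pivalate
Product: 16 8-formyl-3-O-pivaloyl-5,7,4'-tri-O-benzylepiafzelechin-(4β→8)-3,5,7,3',5'-penta-O-benzyl-4'-O-methylepigallocatechin, via ortho-quinone methide 15 (not isolated)
Conditions: 3 (3 equiv), chiral 3,3'-bis(2,4,6-triisopropylphenyl)-1,1'-binaphthyl-2,2'-diyl hydrogen phosphate (10 mol %, the enantiomer that gives the (2R,3R) upper unit), 4 Å molecular sieves, toluene, −20 °C → rt
Reagents that add atoms: none
Why: Proposed new method: the chiral phosphoric acid should ionise the o-hydroxybenzhydrol 14 to the o-QM 15 (a 1-oxadiene held as a hydrogen-bonded ion pair), to which 3 adds in an inverse-electron-demand oxa-Diels–Alder reaction, C3 bonding to C4 and the methide oxygen closing on C2 of the same alkene face, so that the Z geometry becomes 2,3-cis, the pivalate settles anti to the 4-aryl group (3,4-trans, 4β) and the phosphate chooses the face (2R,3R); C3 is the nucleophilic terminus because the 4-benzyloxyphenyl group stabilises charge at C2 far better than the acyloxy group could at C3, and the closest known reaction type is the Brønsted-acid-catalysed [4+2] cycloaddition of o-QMs from o-hydroxybenzhydrols with styrenes and propenylarenes, not yet shown with an enol ester or a methide flanked by four ortho substituents.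

Step 10
Reactants: 6 3,5-bis(benzyloxy)-2-bromophenol; 16 dimer aldehyde of step 9
Product: 18 [2,4-bis(benzyloxy)-6-hydroxyphenyl]methanol attached at C8 of the middle unit of the dimer (mixture of carbinol epimers), via dilithio phenoxide 17 (not isolated)
Conditions: 6 (1.5 equiv), n-BuLi (2.1 equiv per 6), THF, −78 → −40 °C; then 16, −78 → −40 °C; aq NH4Cl; 18 used crude
Reagents that add atoms: none
Why: Phenol deprotonation and bromine–lithium exchange should give the ortho-lithiated lithium phenoxide, which adds to the aldehyde far faster than to the hindered secondary pivalate at low temperature; the carbinol epimers converge in step 11.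

Step 11
Reactants: 18 carbinol of step 10; 3 (Z)-2-[4-(benzyloxy)phenyl]ethenyl pivalate
Product: 20 3-O-pivaloyl-5,7,4'-tri-O-benzylepiafzelechin-(4β→8)-3-O-pivaloyl-5,7,4'-tri-O-benzylepiafzelechin-(4β→8)-3,5,7,3',5'-penta-O-benzyl-4'-O-methylepigallocatechin, via ortho-quinone methide 19 (not isolated)
Conditions: 3 (3 equiv), chiral 3,3'-bis(2,4,6-triisopropylphenyl)-1,1'-binaphthyl-2,2'-diyl hydrogen phosphate (10 mol %, the enantiomer that gives the (2R,3R,4R) top unit), 4 Å molecular sieves, toluene, −20 °C → rt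
Reagents that add atoms: none
Why: Proposed new method: the chiral phosphoric acid should ionise the o-hydroxybenzhydrol 18 (only the top ring A carries a free phenol, so only one quinone methide can form) to the o-QM 19, which is held as a hydrogen-bonded ion pair and reacts with 3 in an asynchronous, concerted inverse-electron-demand oxa-Diels–Alder reaction. The closest known reaction type is the Brønsted-acid-catalysed [4+2] cycloaddition of o-QMs from o-hydroxybenzhydrols with styrenes and propenylarenes to 2,4-diarylchromans; an enol ester partner and a methide flanked by four ortho substituents have not been shown. Ring C of the top unit closes in the [4+2] mode, the four atoms O1–C8a–C4a–C4 of the oxadiene joining C3=C2 of the alkene: C3–C4 forms first and O1 then collapses onto the C2 benzylic cation on the same alkene face before C2–C3 rotation. At C2 and C3 the Z geometry of 3 is transferred suprafacially into the 2,3-cis relationship; at C4 the alkene approaches with its pivalate anti to the twisted 4-aryl group across the forming C3–C4 bond (exo approach to the E-configured methide, the same anti preference that makes captures of 2,3-cis flavan-4-yl cations 4β-selective), giving 3,4-trans; the absolute sense (2R,3R,4R) is set by the chiral phosphate shielding one face of the ion pair. The step needs regioselectivity (C3 to C4, O1 to C2), secured because the 4-benzyloxyphenyl group stabilises charge at C2 far better than the acyloxy group could at C3, and chemoselectivity against Friedel–Crafts capture of the cation by free ring A positions, secured by the excess of 3 and a low concentration of 18.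

Step 12
Reactants: 20 bis-pivalate of step 11
Product: 21 5,7,4'-tri-O-benzylepiafzelechin-(4β→8)-5,7,4'-tri-O-benzylepiafzelechin-(4β→8)-3,5,7,3',5'-penta-O-benzyl-4'-O-methylepigallocatechin
Conditions: LiAlH4, THF, 0 °C → rt; H2O, aq NaOH
Reagents that add atoms: none
Why: Reductive cleavage of the two hindered pivalates by hydride attack at the acyl carbon should free both 3-OH groups without touching the benzyl ethers or any C–O bond at a stereocentre.

Step 13
Reactants: 21 undecabenzyl trimer of step 12
Product: 22 epiafzelechin-(4β→8)-epiafzelechin-(4β→8)-4'-O-methylepigallocatechin (CNP0146516.1)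
Conditions: H2 (1 atm), Pd(OH)2/C, THF/MeOH/H2O, rt
Reagents that add atoms: none
Why: Hydrogenolysis of the eleven benzyl ethers over Pd(OH)2/C under neutral conditions is the standard end-game for benzylated oligomeric flavan-3-ols and should leave the ring C benzylic C2–O1 bonds and the interflavan bonds intact.

## Compound list

1 | 1-(benzyloxy)-4-ethynylbenzene | C#Cc1ccc(OCc2ccccc2)cc1 | starting material
2 | pivalic acid | CC(C)(C)C(=O)O | starting material
3 | (Z)-2-[4-(benzyloxy)phenyl]ethenyl pivalate | CC(C)(C)C(=O)O/C=C\c1ccc(OCc2ccccc2)cc1 | intermediate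
4 | 3,5-bis(benzyloxy)phenol | Oc1cc(OCc2ccccc2)cc(OCc2ccccc2)c1 | starting material
5 | 4,6-bis(benzyloxy)-2-hydroxybenzene-1,3-dicarbaldehyde | O=Cc1c(O)c(C=O)c(OCc2ccccc2)cc1OCc1ccccc1 | intermediate
6 | 3,5-bis(benzyloxy)-2-bromophenol | Oc1cc(OCc2ccccc2)cc(OCc2ccccc2)c1Br | intermediate
7 | (−)-epigallocatechin, (2R,3R) | Oc1cc([C@H]2Oc3cc(O)cc(O)c3C[C@H]2O)cc(O)c1O | starting material
8 | 4'-O-methyl-(−)-epigallocatechin, (2R,3R) | COc1c(O)cc([C@H]2Oc3cc(O)cc(O)c3C[C@H]2O)cc1O | intermediate
9 | 5,7,3',5'-tetra-O-benzyl-4'-O-methylepigallocatechin, (2R,3R) | COc1c(OCc2ccccc2)cc([C@H]2Oc3cc(OCc4ccccc4)cc(OCc4ccccc4)c3C[C@H]2O)cc1OCc1ccccc1 | intermediate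
10 | 3,5,7,3',5'-penta-O-benzyl-4'-O-methylepigallocatechin, (2R,3R) | COc1c(OCc2ccccc2)cc([C@H]2Oc3cc(OCc4ccccc4)cc(OCc4ccccc4)c3C[C@H]2OCc2ccccc2)cc1OCc1ccccc1 | intermediate
11 | 8-bromo-3,5,7,3',5'-penta-O-benzyl-4'-O-methylepigallocatechin, (2R,3R) | COc1c(OCc2ccccc2)cc([C@H]2Oc3c(c(OCc4ccccc4)cc(OCc4ccccc4)c3Br)C[C@H]2OCc2ccccc2)cc1OCc1ccccc1 | intermediate
12 | sodium 3,5-bis(benzyloxy)-2,6-diformylphenolate | [Na+].[O-]c1c(C=O)c(OCc2ccccc2)cc(OCc2ccccc2)c1C=O | intermediate
13 | 8-lithio-3,5,7,3',5'-penta-O-benzyl-4'-O-methylepigallocatechin | COc1c(OCc2ccccc2)cc([C@H]2Oc3c(c(OCc4ccccc4)cc(OCc4ccccc4)c3[Li])C[C@H]2OCc2ccccc2)cc1OCc1ccccc1 | intermediate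
14 | [4,6-bis(benzyloxy)-3-formyl-2-hydroxyphenyl][(2R,3R)-penta-O-benzyl-4'-O-methylepigallocatechin-8-yl]methanol, carbinol epimers | COc1c(OCc2ccccc2)cc([C@H]2Oc3c(c(OCc4ccccc4)cc(OCc4ccccc4)c3C(O)c3c(O)c(C=O)c(OCc4ccccc4)cc3OCc3ccccc3)C[C@H]2OCc2ccccc2)cc1OCc1ccccc1 | intermediate
15 | ortho-quinone methide from 14 (6-(flavan-8-ylmethylidene)-3,5-bis(benzyloxy)-2-formylcyclohexa-2,4-dienone) | COc1c(OCc2ccccc2)cc([C@H]2Oc3c(c(OCc4ccccc4)cc(OCc4ccccc4)c3C=C3C(=O)C(C=O)=C(OCc4ccccc4)C=C3OCc3ccccc3)C[C@H]2OCc2ccccc2)cc1OCc1ccccc1 | intermediate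
16 | 8-formyl-3-O-pivaloyl-5,7,4'-tri-O-benzylepiafzelechin-(4β→8)-3,5,7,3',5'-penta-O-benzyl-4'-O-methylepigallocatechin (upper unit 2R,3R, C4–aryl bond trans to O3) | COc1c(OCc2ccccc2)cc([C@H]2Oc3c(c(OCc4ccccc4)cc(OCc4ccccc4)c3[C@H]3c4c(OCc5ccccc5)cc(OCc5ccccc5)c(C=O)c4O[C@H](c4ccc(OCc5ccccc5)cc4)[C@@H]3OC(=O)C(C)(C)C)C[C@H]2OCc2ccccc2)cc1OCc1ccccc1 | intermediate
17 | lithium 3,5-bis(benzyloxy)-2-lithiophenolate | [Li+].[O-]c1cc(OCc2ccccc2)cc(OCc2ccccc2)c1[Li] | intermediate
18 | dimer 16 with the 8-formyl group of the middle unit converted into CH(OH)[2,4-bis(benzyloxy)-6-hydroxyphenyl], carbinol epimers | COc1c(OCc2ccccc2)cc([C@H]2Oc3c(c(OCc4ccccc4)cc(OCc4ccccc4)c3[C@H]3c4c(OCc5ccccc5)cc(OCc5ccccc5)c(C(O)c5c(O)cc(OCc6ccccc6)cc5OCc5ccccc5)c4O[C@H](c4ccc(OCc5ccccc5)cc4)[C@@H]3OC(=O)C(C)(C)C)C[C@H]2OCc2ccccc2)cc1OCc1ccccc1 | intermediate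
19 | ortho-quinone methide from 18 (6-methylidene-3,5-bis(benzyloxy)cyclohexa-2,4-dienone bearing C8 of the middle unit on the methide carbon) | COc1c(OCc2ccccc2)cc([C@H]2Oc3c(c(OCc4ccccc4)cc(OCc4ccccc4)c3[C@H]3c4c(OCc5ccccc5)cc(OCc5ccccc5)c(C=C5C(=O)C=C(OCc6ccccc6)C=C5OCc5ccccc5)c4O[C@H](c4ccc(OCc5ccccc5)cc4)[C@@H]3OC(=O)C(C)(C)C)C[C@H]2OCc2ccccc2)cc1OCc1ccccc1 | intermediate
20 | undecabenzyl trimer 3,3-bis-O-pivalate (top and middle units 2R,3R with 4β interflavan bonds, bottom unit 2R,3R) | COc1c(OCc2ccccc2)cc([C@H]2Oc3c(c(OCc4ccccc4)cc(OCc4ccccc4)c3[C@H]3c4c(OCc5ccccc5)cc(OCc5ccccc5)c([C@H]5c6c(OCc7ccccc7)cc(OCc7ccccc7)cc6O[C@H](c6ccc(OCc7ccccc7)cc6)[C@@H]5OC(=O)C(C)(C)C)c4O[C@H](c4ccc(OCc5ccccc5)cc4)[C@@H]3OC(=O)C(C)(C)C)C[C@H]2OCc2ccccc2)cc1OCc1ccccc1 | intermediate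
21 | undecabenzyl trimer with free 3-OH on the top and middle units | COc1c(OCc2ccccc2)cc([C@H]2Oc3c(c(OCc4ccccc4)cc(OCc4ccccc4)c3[C@H]3c4c(OCc5ccccc5)cc(OCc5ccccc5)c([C@H]5c6c(OCc7ccccc7)cc(OCc7ccccc7)cc6O[C@H](c6ccc(OCc7ccccc7)cc6)[C@@H]5O)c4O[C@H](c4ccc(OCc5ccccc5)cc4)[C@@H]3O)C[C@H]2OCc2ccccc2)cc1OCc1ccccc1 | intermediate
22 | epiafzelechin-(4β→8)-epiafzelechin-(4β→8)-4'-O-methylepigallocatechin (CNP0146516.1) | COc1c(O)cc([C@H]2Oc3c(c(O)cc(O)c3[C@H]3c4c(O)cc(O)c([C@H]5c6c(O)cc(O)cc6O[C@H](c6ccc(O)cc6)[C@@H]5O)c4O[C@H](c4ccc(O)cc4)[C@@H]3O)C[C@H]2O)cc1O | target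

## Step count and risks

Total step count: 13. Longest linear sequence: 10 steps (steps 4–13, from (−)-epigallocatechin 7).

**Step 11 (Proposed new method).** The highly stabilised, crowded o-QM may react too slowly with the enol ester, so that Friedel–Crafts self-condensation takes over. Bond rotation in an open benzylic cation may erode the 2,3-cis relationship. Facial selectivity may be poor if catalyst and substrate are mismatched. The fallback uses known flavan-4-yl cation chemistry, sets out from 10 and comes back at 21. Commercial (−)-epiafzelechin would be benzylated (BnBr, K2CO3, DMF) to 5,7,4'-tri-O-benzylepiafzelechin F1. Oxidation at C4 with 2,3-dichloro-5,6-dicyano-1,4-benzoquinone in the presence of 2-ethoxyethanol (CH2Cl2, rt) would give the 4β-(2-ethoxyethoxy) ether F2. Me3SiOTf-catalysed condensation of F2 with an excess of 10 (CH2Cl2, −78 °C) would give the 4β→8 dimer F3, by attack of C8 of 10 anti to the 3-OH. A second condensation of F2 with an excess of F3, at C8 of its upper unit, would give 21, which enters step 13.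

**Step 9 (Proposed new method).** The same three processes threaten this step: slow cycloaddition, loss of alkene geometry in a stepwise path and poor facial selectivity. In addition the free formyl group may condense under the acid conditions. The fallback uses known chemistry, sets out from 10 and comes back at 16. The dimer F3, made from 10 and F2 as described above, would be acylated (pivaloyl chloride, 4-(dimethylamino)pyridine, pyridine) to the 3-O-pivalate F4. Vilsmeier–Haack formylation (POCl3, DMF, 0 °C → rt) at C8 of the upper unit, the most nucleophilic free ring A position, would give 16.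

**Step 8.** The aryllithium may be quenched by adventitious proton transfer, may add sluggishly to the deactivated phenoxide-aldehyde, or may add twice. The fallback reverses the polarity of the C4–C8 bond construction, sets out from 11 and comes back at 16. Bromine–lithium exchange of 11 (n-BuLi, THF, −78 °C) and a DMF quench would give the 8-carbaldehyde F5. Addition of the dilithio phenoxide 17 would give the carbinol F6. Annulation of F6 with 3 under the conditions of step 9 would give the 3-O-pivaloyl dimer F4, which would be formylated as above (POCl3, DMF) to 16.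

## Further compounds

F1 | step 11 | 5,7,4'-tri-O-benzyl-(−)-epiafzelechin, (2R,3R) | C(Oc1ccc(cc1)[C@H]1Oc2cc(OCc3ccccc3)cc(OCc3ccccc3)c2C[C@H]1O)c1ccccc1
F2 | step 11 | 4β-(2-ethoxyethoxy)-5,7,4'-tri-O-benzylepiafzelechin | CCOCCO[C@H]1c2c(OCc3ccccc3)cc(OCc3ccccc3)cc2O[C@H](c2ccc(OCc3ccccc3)cc2)[C@@H]1O
F3 | step 11 | 5,7,4'-tri-O-benzylepiafzelechin-(4β→8)-3,5,7,3',5'-penta-O-benzyl-4'-O-methylepigallocatechin | COc1c(OCc2ccccc2)cc([C@H]2Oc3c(c(OCc4ccccc4)cc(OCc4ccccc4)c3[C@H]3c4c(OCc5ccccc5)cc(OCc5ccccc5)cc4O[C@H](c4ccc(OCc5ccccc5)cc4)[C@@H]3O)C[C@H]2OCc2ccccc2)cc1OCc1ccccc1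
F4 | step 9 | 3-O-pivaloyl-5,7,4'-tri-O-benzylepiafzelechin-(4β→8)-3,5,7,3',5'-penta-O-benzyl-4'-O-methylepigallocatechin | COc1c(OCc2ccccc2)cc([C@H]2Oc3c(c(OCc4ccccc4)cc(OCc4ccccc4)c3[C@H]3c4c(OCc5ccccc5)cc(OCc5ccccc5)cc4O[C@H](c4ccc(OCc5ccccc5)cc4)[C@@H]3OC(=O)C(C)(C)C)C[C@H]2OCc2ccccc2)cc1OCc1ccccc1
F5 | step 8 | 8-formyl-3,5,7,3',5'-penta-O-benzyl-4'-O-methylepigallocatechin | COc1c(OCc2ccccc2)cc([C@H]2Oc3c(c(OCc4ccccc4)cc(OCc4ccccc4)c3C=O)C[C@H]2OCc2ccccc2)cc1OCc1ccccc1
F6 | step 8 | [2,4-bis(benzyloxy)-6-hydroxyphenyl][penta-O-benzyl-4'-O-methylepigallocatechin-8-yl]methanol, carbinol epimers | COc1c(OCc2ccccc2)cc([C@H]2Oc3c(c(OCc4ccccc4)cc(OCc4ccccc4)c3C(O)c3c(O)cc(OCc4ccccc4)cc3OCc3ccccc3)C[C@H]2OCc2ccccc2)cc1OCc1ccccc1
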